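**Plan** (indenone numbering: C1 carbonyl, C2, C3 methyl-bearing, C3a, C4 formyl, C6, C7, C7a)

1. Retrosynthesis: the C4 aldehyde is unmasked last from a dioxolane; the five-membered ring is cut at C1–C7a (aryl–acyl bond) and at C2=C3, leading back to an enol ester in which the azulenylacetyl unit C1–C2 sits on the enol oxygen of the aryl methyl ketone (C3) beside a bromide at C7a.
2. Further cuts: the enol ester C–O bond (bromo ketone + azulenylacetyl chloride), the C6–azulene bond (guaiazulene + aryl bromide) and the acetyl–arene bond, back to symmetric 3,5-dibromo-4-methylbenzaldehyde, guaiazulene and ethyl diazoacetate.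
3. Forward: the benzene ring and both azulenes are bought; acetal formation, ortho-lithiation/acetylation, arylation at the less hindered bromide and O-acylation follow, then one anionic cascade closes the five-membered ring and hydrolysis frees the aldehyde.
4. Enabling feature: C1 and C3 hang on the adjacent arene carbons C7a and C3a, so a C3–O–C1 bridge holds the ester carbonyl C1 in a five-membered array with a carbanion at C7a; after the acyl shift the freed C3 ketone lies in a five-membered array with the C2 methylene, which is acidified by the C1 carbonyl and the azulene.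
5. Stereochemistry: the target has no stereocentre; the aryl–azulene axes carry no descriptor and are assumed not to be configurationally fixed, and the two centres of the aldol intermediate disappear on dehydration.

Key step: step 8

In the step lines, Az stands for the 5-isopropyl-3,8-dimethylazulen-1-yl (guaiazulen-3-yl) group; the compound list gives full names.

Step 1
Reactants: 1 3,5-dibromo-4-methylbenzaldehyde; 2 ethane-1,2-diol
Product: 3 2-(3,5-dibromo-4-methylphenyl)-1,3-dioxolane
Conditions: 2 (3 equiv), TsOH·H2O (cat.), toluene, reflux, Dean–Stark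
Reagents that add atoms: ethane-1,2-diol (2), OCCO
Why: Acid-catalysed acetalisation with azeotropic removal of water masks the aldehyde against the bases and organolithium reagents used later and places an oxygen donor next to the ring C–H that is to be lithiated.

Step 2
Reactants: 3 2-(3,5-dibromo-4-methylphenyl)-1,3-dioxolane; 4 N-methoxy-N-methylacetamide
Product: 6 1-[2,4-dibromo-6-(1,3-dioxolan-2-yl)-3-methylphenyl]ethan-1-one, via aryllithium 5 (not isolated)
Conditions: LiN(iPr)2 (1.1 equiv), THF, −78 °C; then 4, −78 → −40 °C; then H2O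
Reagents that add atoms: N-methoxy-N-methylacetamide (4), CC(=O)N(C)OC
Why: Directed ortho-lithiation followed by Weinreb ketone synthesis: the two ring hydrogens of symmetric 3 are equivalent and each lies between a bromine and the dioxolane, so deprotonation can occur at one site only (kept at −78 °C to avoid aryne formation), and the chelated adduct with 4 releases the methyl ketone only on quench.

Step 3
Reactants: 6 1-[2,4-dibromo-6-(1,3-dioxolan-2-yl)-3-methylphenyl]ethan-1-one; 7 guaiazulene
Product: 8 1-[2-bromo-6-(1,3-dioxolan-2-yl)-4-Az-3-methylphenyl]ethan-1-one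
Conditions: 7 (1.5 equiv), Pd(OAc)2 (5 mol %), KOAc (2 equiv), DMAc, 120 °C
Reagents that add atoms: guaiazulene (7), c1cc(C)c2cc(C(C)C)ccc(C)c1-2
Why: Palladium-catalysed direct C–H arylation of guaiazulene, in which oxidative addition should prefer the bromide para to the acetyl group with a single ortho substituent over the bromide wedged between acetyl and methyl, and electrophilic palladation of the azulene should occur at C3 of guaiazulene, its most nucleophilic position.

Step 4
Reactants: 7 guaiazulene; 9 ethyl diazoacetate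
Product: 10 ethyl 2-Az-acetate
Conditions: 9 (slow addition), Cu(acac)2 (5 mol %), CH2Cl2, 40 °C
Reagents that add atoms: ethyl diazoacetate (9), CCOC(=O)C=[N+]=[N-]
Why: Copper-carbenoid C–H functionalisation (formal C–H insertion): the electrophilic copper carbene from 9 is attacked by the nucleophilic C3 of guaiazulene and a proton shift restores the azulene, which should give the azulenylacetate without touching the seven-membered ring.

Step 5
Reactants: 10 ethyl 2-Az-acetate
Product: 11 2-Az-acetic acid
Conditions: LiOH, THF/H2O, 23 °C; then aq. HCl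
Reagents that add atoms: lithium hydroxide, [Li+].[OH-]
Why: Saponification of the ethyl ester followed by mild acidification should give the free arylacetic acid, the azulene being inert to aqueous base.

Step 6
Reactants: 11 2-Az-acetic acid
Product: 12 2-Az-acetyl chloride
Conditions: 1-chloro-N,N,2-trimethylprop-1-en-1-amine (1.2 equiv), CH2Cl2, 0 → 23 °C; used crude
Reagents that add atoms: 1-chloro-N,N,2-trimethylprop-1-en-1-amine (Ghosez reagent), CC(C)=C(Cl)N(C)C
Why: Acid chloride formation with the Ghosez chloroenamine runs under neutral conditions, with no HCl and no Vilsmeier-type electrophile that could attack the azulene.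

Step 7
Reactants: 8 1-[2-bromo-6-(1,3-dioxolan-2-yl)-4-Az-3-methylphenyl]ethan-1-one; 12 2-Az-acetyl chloride
Product: 14 1-[2-bromo-6-(1,3-dioxolan-2-yl)-4-Az-3-methylphenyl]ethenyl 2-Az-acetate, via potassium enolate 13 (not isolated)
Conditions: KN(SiMe3)2 (1.05 equiv), THF, −78 °C; then 12, −78 → 0 °C
Reagents that add atoms: 2-Az-acetyl chloride (12), ClC(=O)Cc1cc(C)c2cc(C(C)C)ccc(C)c1-2
Why: Enolate O-acylation (enol ester formation): the methyl ketone has a single enolisable position and its dissociated potassium enolate should react with the hard acid chloride at oxygen at low temperature, which installs the C3–O–C1 bridge.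

Step 8
Reactants: 14 1-[2-bromo-6-(1,3-dioxolan-2-yl)-4-Az-3-methylphenyl]ethenyl 2-Az-acetate
Product: 18 4-(1,3-dioxolan-2-yl)-2,6-di-Az-3,7-dimethyl-1H-inden-1-one, via aryllithium 15 (not isolated), via lithium enolate 16 (not isolated), via aldol 17 (not isolated)
Conditions: t-BuLi (2.1 equiv), THF, −100 → −20 °C; then MeOH, 23 °C
Reagents that add atoms: none
Why: Proposed new method: bromine–lithium exchange at C7a (the second equivalent of t-BuLi destroys t-BuBr) gives an aryllithium that attacks the ester carbonyl C1 held on the enol oxygen of C3, the resulting five-membered alkoxide collapses with the enolate of the C3 methyl ketone as leaving group (C1–C7a formed, O–C1 broken), and after proton exchange the C2 methylene adds as its enolate to the freed C3 ketone and the aldol loses water under LiOMe/MeOH (C2=C3 formed). The closest known reaction types are the anionic homo-Fries (1,4 O-to-C acyl) shift of 2-bromobenzyl esters and Parham cyclisations for the first half and the base-mediated cyclodehydration of ortho-diacylbenzenes to indenones for the second; new is the enol ester serving at once as ketone mask and as acyl donor. The transient oxygen ring forms 5-exo-trig and the carbocyclic five-membered ring closes by a 5-exo-trig (enolexo) aldol addition followed by E1cB dehydration. No stereocentre remains, since the two centres of aldol 17 are formed without control and are erased on dehydration. The step needs exchange to outrun carbonyl addition and proton transfer, which is secured by t-BuLi at −100 °C and by intramolecular delivery through a five-membered transition state, and it needs the aldol to close from C2 onto C3 and not from the C3 methyl onto C1, which is secured by the higher acidity of the C2 methylene (flanked by the C1 carbonyl and the azulene), by the less hindered methyl ketone as acceptor and by reversibility of the aldol under methoxide, which drains to the tetrasubstituted enone.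

Step 9
Reactants: 18 4-(1,3-dioxolan-2-yl)-2,6-di-Az-3,7-dimethyl-1H-inden-1-one
Product: 19 2,6-di-Az-3,7-dimethyl-1-oxo-1H-indene-4-carbaldehyde (CNP0222726.0)
Conditions: pyridinium p-toluenesulfonate (cat.), acetone/H2O, 50 °C
Reagents that add atoms: water, O
Why: Acid-catalysed acetal hydrolysis under mild conditions that the azulenes and the enone should tolerate, while condensation of the freed aldehyde with the C3 methyl group is not expected because it would give a strained peri-fused ring.

**Compound list**

1 | 3,5-dibromo-4-methylbenzaldehyde | Cc1c(Br)cc(C=O)cc1Br | starting material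
2 | ethane-1,2-diol | OCCO | starting material
3 | 2-(3,5-dibromo-4-methylphenyl)-1,3-dioxolane | Cc1c(Br)cc(C2OCCO2)cc1Br | intermediate
4 | N-methoxy-N-methylacetamide | CC(=O)N(C)OC | starting material
5 | [2,4-dibromo-6-(1,3-dioxolan-2-yl)-3-methylphenyl]lithium | [Li]c1c(C2OCCO2)cc(Br)c(C)c1Br | intermediate
6 | 1-[2,4-dibromo-6-(1,3-dioxolan-2-yl)-3-methylphenyl]ethan-1-one | CC(=O)c1c(C2OCCO2)cc(Br)c(C)c1Br | intermediate
7 | guaiazulene (7-isopropyl-1,4-dimethylazulene) | c1cc(C)c2cc(C(C)C)ccc(C)c1-2 | starting material
8 | 1-[2-bromo-6-(1,3-dioxolan-2-yl)-4-(5-isopropyl-3,8-dimethylazulen-1-yl)-3-methylphenyl]ethan-1-one | CC(=O)c1c(C2OCCO2)cc(-c2cc(C)c3cc(C(C)C)ccc(C)c2-3)c(C)c1Br | intermediate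
9 | ethyl diazoacetate | CCOC(=O)C=[N+]=[N-] | starting material
10 | ethyl 2-(5-isopropyl-3,8-dimethylazulen-1-yl)acetate | CCOC(=O)Cc1cc(C)c2cc(C(C)C)ccc(C)c1-2 | intermediate
11 | 2-(5-isopropyl-3,8-dimethylazulen-1-yl)acetic acid | OC(=O)Cc1cc(C)c2cc(C(C)C)ccc(C)c1-2 | intermediate
12 | 2-(5-isopropyl-3,8-dimethylazulen-1-yl)acetyl chloride | ClC(=O)Cc1cc(C)c2cc(C(C)C)ccc(C)c1-2 | intermediate
13 | potassium 1-[2-bromo-6-(1,3-dioxolan-2-yl)-4-(5-isopropyl-3,8-dimethylazulen-1-yl)-3-methylphenyl]ethen-1-olate | [K]OC(=C)c1c(C2OCCO2)cc(-c2cc(C)c3cc(C(C)C)ccc(C)c2-3)c(C)c1Br | intermediate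
14 | 1-[2-bromo-6-(1,3-dioxolan-2-yl)-4-(5-isopropyl-3,8-dimethylazulen-1-yl)-3-methylphenyl]ethenyl 2-(5-isopropyl-3,8-dimethylazulen-1-yl)acetate | C=C(OC(=O)Cc1cc(C)c2cc(C(C)C)ccc(C)c1-2)c1c(C2OCCO2)cc(-c2cc(C)c3cc(C(C)C)ccc(C)c2-3)c(C)c1Br | intermediate
15 | [3-(1,3-dioxolan-2-yl)-5-(5-isopropyl-3,8-dimethylazulen-1-yl)-6-methyl-2-(1-{[(5-isopropyl-3,8-dimethylazulen-1-yl)acetyl]oxy}ethenyl)phenyl]lithium | C=C(OC(=O)Cc1cc(C)c2cc(C(C)C)ccc(C)c1-2)c1c(C2OCCO2)cc(-c2cc(C)c3cc(C(C)C)ccc(C)c2-3)c(C)c1[Li] | intermediate
16 | lithium 1-{6-(1,3-dioxolan-2-yl)-4-(5-isopropyl-3,8-dimethylazulen-1-yl)-2-[(5-isopropyl-3,8-dimethylazulen-1-yl)acetyl]-3-methylphenyl}ethen-1-olate | [Li]OC(=C)c1c(C2OCCO2)cc(-c2cc(C)c3cc(C(C)C)ccc(C)c2-3)c(C)c1C(=O)Cc1cc(C)c2cc(C(C)C)ccc(C)c1-2 | intermediate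
17 | 4-(1,3-dioxolan-2-yl)-3-hydroxy-2,6-bis(5-isopropyl-3,8-dimethylazulen-1-yl)-3,7-dimethyl-2,3-dihydro-1H-inden-1-one (racemic mixture of diastereomers, configuration at C2 and C3 not controlled) | CC1(O)C(c2cc(C)c3cc(C(C)C)ccc(C)c2-3)C(=O)c2c(C)c(-c3cc(C)c4cc(C(C)C)ccc(C)c3-4)cc(C3OCCO3)c21 | intermediate
18 | 4-(1,3-dioxolan-2-yl)-2,6-bis(5-isopropyl-3,8-dimethylazulen-1-yl)-3,7-dimethyl-1H-inden-1-one | CC1=C(c2cc(C)c3cc(C(C)C)ccc(C)c2-3)C(=O)c2c(C)c(-c3cc(C)c4cc(C(C)C)ccc(C)c3-4)cc(C3OCCO3)c21 | intermediate
19 | 2,6-bis(5-isopropyl-3,8-dimethylazulen-1-yl)-3,7-dimethyl-1-oxo-1H-indene-4-carbaldehyde (CNP0222726.0; no stereocentre) | CC1=C(c2cc(C)c3cc(C(C)C)ccc(C)c2-3)C(=O)c2c(C)c(-c3cc(C)c4cc(C(C)C)ccc(C)c3-4)cc(C=O)c21 | target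

**Step count and risks**

Total step count: 9. Longest linear sequence: 6 steps (1, 2, 3, 7, 8, 9 from compound 1; equally 4, 5, 6, 7, 8, 9 from guaiazulene).

Steps most likely to fail:

Step 8 (Proposed new method). The bromine–lithium exchange may be outrun by attack of t-BuLi on the ester carbonyl or on a seven-membered azulene ring. The aryllithium may be quenched by proton transfer from the azulenylacetyl methylene. The aldol may close from the wrong enolate. The fallback drops the bridge and uses known acylative cross-coupling; it sets out from 8 and returns at 18. Zinc insertion into 8 (Zn dust, LiCl, THF, 50 °C; the ortho acetyl group activates the bromide and the arylzinc tolerates the ketone) would give [2-acetyl-3-(1,3-dioxolan-2-yl)-5-Az-6-methylphenyl]zinc bromide F1. Negishi acylation of F1 with acid chloride 12 (Pd(PPh3)4, THF, 23 °C) would give the ortho-diacylbenzene 1-[2-acetyl-3-(1,3-dioxolan-2-yl)-5-Az-6-methylphenyl]-2-Az-ethan-1-one F2. K2CO3 in MeOH would then cyclodehydrate F2 to 18.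

Step 7. The enolate may be acylated at carbon, or may act as a base towards the acidic methylene of 12 and divert it to the ketene. The fallback avoids any strong base in the presence of the acyl donor; it sets out from 8 and returns at 14. Soft enolisation of 8 with Me3SiOTf/Et3N (CH2Cl2, 0 °C) would give the silyl enol ether {1-[2-bromo-6-(1,3-dioxolan-2-yl)-4-Az-3-methylphenyl]ethenyl}oxy(trimethyl)silane F3. Acid chloride 12 would be converted with KF/18-crown-6 (MeCN) into 2-Az-acetyl fluoride F4. Fluoride-catalysed acyl transfer between F3 and F4 (Bu4N[Ph3SiF2] cat., THF, 0 °C) should acylate the naked enolate at oxygen and give 14.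

Step 3. The azulene may be arylated at its C2 or at its C4 methyl group instead of C3, and oxidative addition may also occur at the hindered bromide, leading to double coupling. The fallback fixes the azulene position by halogenation and uses a cross-coupling; it sets out from 6 (with guaiazulene 7) and returns at 8. Bromination of 7 with NBS (hexane, 0 °C) would give 1-bromo-5-isopropyl-3,8-dimethylazulene F5, used at once. Miyaura borylation of F5 (B2pin2, PdCl2(dppf), KOAc, dioxane, 80 °C) would give 2-(5-isopropyl-3,8-dimethylazulen-1-yl)-4,4,5,5-tetramethyl-1,3,2-dioxaborolane F6. Suzuki–Miyaura coupling of F6 with 6 (Pd(OAc)2, SPhos, K3PO4, toluene/H2O, 80 °C) at the less hindered bromide should give 8.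

**Further compounds**

F1 | step 8 | [2-acetyl-3-(1,3-dioxolan-2-yl)-5-(5-isopropyl-3,8-dimethylazulen-1-yl)-6-methylphenyl]zinc bromide | CC(=O)c1c(C2OCCO2)cc(-c2cc(C)c3cc(C(C)C)ccc(C)c2-3)c(C)c1[Zn]Br
F2 | step 8 | 1-[2-acetyl-3-(1,3-dioxolan-2-yl)-5-(5-isopropyl-3,8-dimethylazulen-1-yl)-6-methylphenyl]-2-(5-isopropyl-3,8-dimethylazulen-1-yl)ethan-1-one | CC(=O)c1c(C2OCCO2)cc(-c2cc(C)c3cc(C(C)C)ccc(C)c2-3)c(C)c1C(=O)Cc1cc(C)c2cc(C(C)C)ccc(C)c1-2
F3 | step 7 | {1-[2-bromo-6-(1,3-dioxolan-2-yl)-4-(5-isopropyl-3,8-dimethylazulen-1-yl)-3-methylphenyl]ethenyl}oxy(trimethyl)silane | C=C(O[Si](C)(C)C)c1c(C2OCCO2)cc(-c2cc(C)c3cc(C(C)C)ccc(C)c2-3)c(C)c1Br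
F4 | step 7 | 2-(5-isopropyl-3,8-dimethylazulen-1-yl)acetyl fluoride | O=C(F)Cc1cc(C)c2cc(C(C)C)ccc(C)c1-2
F5 | step 3 | 1-bromo-5-isopropyl-3,8-dimethylazulene | Brc1cc(C)c2cc(C(C)C)ccc(C)c1-2
F6 | step 3 | 2-(5-isopropyl-3,8-dimethylazulen-1-yl)-4,4,5,5-tetramethyl-1,3,2-dioxaborolane | CC1(C)OB(c2cc(C)c3cc(C(C)C)ccc(C)c2-3)OC1(C)C
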